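**Strategy.** Atoms are numbered as in the target SMILES. Everything rests on cutting the C10–C11 bond next to the E-trisubstituted alkene C11=C12 (methyl C13). The key step exploits the fact that the segment C14–C20, with the C16 stereocentre and its isopropenyl group, is ring-opened limonene. In one operation, zirconium-catalysed methylalumination of the limonene-derived terminal alkyne, zinc exchange and palladium-catalysed coupling with a primary alkyl iodide install C13, fix the E geometry and join two chiral-pool pieces. The precursors are (R)-5,6-dimethylhept-6-en-1-yne and an (S)-configured, silyl-capped iodide carrying C7. The C5 alkyne is then unmasked, hydroaluminated and added SN2′ under copper catalysis to the allylic phosphate of the six-membered ring (C23–C30), creating quaternary C3.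

Key step: step 12

Remark: the facial sense of the two catalyst-controlled steps (14 and 27) is assigned by analogy with the accepted models for these catalyst classes; if a model run shows the opposite sense, the mirror-image catalyst is used.

**Alkyne fragment (C11–C20) from (S)-limonene**

Step 1
Reactants: 1 (S)-(−)-limonene
Product: 2 (4S)-limonene 1,2-oxide (cis/trans mixture at the oxirane)
Conditions: mCPBA (1.0 equiv), NaHCO3, CH2Cl2, 0 °C
Reagents that add atoms: 3-chloroperoxybenzoic acid, OOC(=O)c1cccc(Cl)c1
Why: Prilezhaev epoxidation should be faster at the electron-richer trisubstituted ring alkene than at the 1,1-disubstituted isopropenyl group, and the oxirane configuration does not matter because both carbons become carbonyls in step 2.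

Step 2
Reactants: 2 (4S)-limonene 1,2-oxide
Product: 4 (S)-6-oxo-3-(prop-1-en-2-yl)heptanal, via limonene-1,2-diol 3 (not isolated)
Conditions: HIO4·2H2O, THF/H2O, 0 °C to rt
Reagents that add atoms: water, O
Why: Periodic acid opens the oxirane to the vicinal diol and cleaves it in the same flask (Malaprade glycol cleavage), and the stereocentre is β to the new aldehyde and therefore not epimerisable.

Step 3
Reactants: 4 (S)-6-oxo-3-(prop-1-en-2-yl)heptanal
Product: 5 (S)-6-oxo-3-(prop-1-en-2-yl)heptanoic acid
Conditions: NaClO2, NaH2PO4, 2-methylbut-2-ene, t-BuOH/H2O, 0 °C to rt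
Reagents that add atoms: sodium chlorite, [Na+].[O-]Cl=O
Why: Pinnick oxidation converts the aldehyde to the acid without touching the methyl ketone, and the alkene scavenger intercepts hypochlorous acid before it can add to the isopropenyl group.

Step 4
Reactants: 5 (S)-6-oxo-3-(prop-1-en-2-yl)heptanoic acid
Product: 7 (R)-5,6-dimethylhept-6-en-2-one, via Barton ester 6 (not isolated)
Conditions: N-hydroxypyridine-2-thione, DCC, DMAP (cat.), CH2Cl2, rt, dark; then t-BuSH (excess), hν (tungsten lamp), rt
Reagents that add atoms: none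
Why: Barton reductive decarboxylation turns CH2CO2H into methyl C17, the primary radical being trapped by the thiol much faster than it can close onto the neighbouring alkene; the stereocentre keeps its spatial arrangement and its descriptor changes from S to R only because the ligand priorities change.

Step 5
Reactants: 7 (R)-5,6-dimethylhept-6-en-2-one
Product: 9 (R)-5,6-dimethylhept-6-en-1-yne, via enol phosphate 8 (not isolated)
Conditions: LiN(i-Pr)2 (1.05 equiv), THF, −78 °C; ClP(O)(OEt)2, −78 °C to rt; then LiN(i-Pr)2 (2.3 equiv), −78 °C to rt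
Reagents that add atoms: none
Why: Kinetic deprotonation on the methyl side, O-phosphorylation and base-induced elimination of diethyl phosphate give the terminal alkyne (Negishi enol phosphate route), with the stereocentre three carbons from the carbonyl and thus safe.

**Iodide fragment (C5–C10) from (S)-methylsuccinic acid**

Step 6
Reactants: 10 (S)-methylsuccinic acid
Product: 11 (S)-methylsuccinic anhydride
Conditions: AcCl, reflux
Reagents that add atoms: none
Why: Acyl chloride-mediated cyclodehydration of a 1,4-diacid to the five-membered anhydride runs without base, so the α-stereocentre (future C7) should not epimerise.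

Step 7
Reactants: 11 (S)-methylsuccinic anhydride
Product: 13 (S)-3-methyloxolan-2-one, via hydroxy acid 12 (not isolated)
Conditions: LiBH(s-Bu)3 (2.1 equiv), THF, −78 to 0 °C; then aq. HCl, rt
Reagents that add atoms: none
Why: The bulky trialkylborohydride should attack the less hindered carbonyl, remote from the methyl group (regioselective hydride reduction of an unsymmetrical cyclic anhydride), so acidification closes the α-methyl lactone with the stereocentre unchanged.

Step 8
Reactants: 13 (S)-3-methyloxolan-2-one
Product: 14 (3S)-3-methyloxolan-2-ol (anomeric mixture)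
Conditions: i-Bu2AlH (1.05 equiv), CH2Cl2, −78 °C
Reagents that add atoms: none
Why: Partial reduction of a γ-lactone with i-Bu2AlH at low temperature stops at the lactol because the aluminium hemiacetal survives until work-up.

Step 9
Reactants: 14 (3S)-3-methyloxolan-2-ol
Product: 15 (S)-3-methylpent-4-yn-1-ol
Conditions: dimethyl (1-diazo-2-oxopropyl)phosphonate, K2CO3, MeOH, 0 °C to rt
Reagents that add atoms: dimethyl (1-diazo-2-oxopropyl)phosphonate, COP(=O)(OC)C(=[N+]=[N-])C(C)=O
Why: The open hydroxy aldehyde form of the lactol undergoes Seyferth–Gilbert homologation in its Ohira–Bestmann variant, whose mild carbonate base and low temperature should spare the α-methyl stereocentre.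

Step 10
Reactants: 15 (S)-3-methylpent-4-yn-1-ol
Product: 17 (S)-3-methyl-5-(trimethylsilyl)pent-4-yn-1-ol, via bis-silyl ether 16 (not isolated)
Conditions: n-BuLi (2.2 equiv), THF, −78 °C; Me3SiCl (2.4 equiv), −78 °C to rt; then 1 M aq. HCl, rt
Reagents that add atoms: chlorotrimethylsilane, C[Si](C)(C)Cl
Why: Double deprotonation, C,O-bis-silylation and selective acid hydrolysis of the labile silyl ether is the standard way to cap the terminal alkyne of an alkynol.

Step 11
Reactants: 17 (S)-3-methyl-5-(trimethylsilyl)pent-4-yn-1-ol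
Product: 18 (S)-(5-iodo-3-methylpent-1-yn-1-yl)trimethylsilane
Conditions: I2, PPh3, imidazole, CH2Cl2, 0 °C to rt
Reagents that add atoms: iodine, II
Why: Appel-type iodination (Garegg–Samuelsson conditions) converts the primary alcohol to the iodide by SN2 displacement of the oxyphosphonium ion, two carbons away from the stereocentre.

**Key coupling and unmasking of the alkyne**

Step 12
Reactants: 9 (R)-5,6-dimethylhept-6-en-1-yne; 18 (S)-(5-iodo-3-methylpent-1-yn-1-yl)trimethylsilane
Product: 21 trimethyl[(3S,6E,10R)-3,7,10,11-tetramethyldodeca-6,11-dien-1-yn-1-yl]silane, via alkenylalane 19 (not isolated), via alkenylzinc chloride 20 (not isolated)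
Conditions: 9 (1.5 equiv), Me3Al (3 equiv), Cp2ZrCl2 (0.3 equiv), CH2Cl2, 0 °C to rt; volatiles removed; ZnCl2, THF, 0 °C; then 18, Pd2(dba)3 (2 mol %), PCyp3 (8 mol %), N-methylimidazole, THF/NMP, 80 °C
Reagents that add atoms: trimethylaluminium, C[Al](C)C
Why: The Cp2ZrCl2/Me3Al system adds methyl and metal syn across the terminal alkyne, methyl going to the internal carbon C12 and aluminium to C11, so the E geometry of C11=C12 is fixed before any coupling (Negishi zirconium-catalysed carboalumination). Exchange with ZnCl2 gives the alkenylzinc chloride, which transmetalates to the alkylpalladium iodide formed by oxidative addition of the primary iodide to zerovalent palladium carrying the bulky, electron-rich PCyp3, and reductive elimination forms C10–C11 with retention of alkene geometry (Negishi coupling of an alkenylzinc with an unactivated alkyl iodide). No ring is closed and no stereocentre is created; C7 and C16 are spectators, each at least two sp3 carbons from a metal-bearing carbon. The step needs chemoselectivity for the terminal alkyne over the isopropenyl alkene, which is intrinsic because 1,1-disubstituted alkenes do not carbometalate under these conditions, and the silyl cap on C5 keeps the second alkyne from being deprotonated or carbometalated. β-Hydride elimination from the alkylpalladium should be held back by the trialkylphosphine and N-methylimidazole, and removal of excess Me3Al before the zinc exchange limits competing methyl transfer.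

Step 13
Reactants: 21 trimethyl[(3S,6E,10R)-3,7,10,11-tetramethyldodeca-6,11-dien-1-yn-1-yl]silane
Product: 22 (3S,6E,10R)-3,7,10,11-tetramethyldodeca-6,11-dien-1-yne
Conditions: K2CO3, MeOH/THF, rt
Reagents that add atoms: none
Why: Methoxide-mediated protodesilylation cleaves the C(sp)–Si bond selectively and leaves the alkenes and both stereocentres untouched.

**Ring fragment (C1–C4, C21–C32)**

Step 14
Reactants: 23 propanal; 24 methyl vinyl ketone
Product: 25 (S)-2-methyl-5-oxohexanal
Conditions: (R)-2-[methoxy(diphenyl)methyl]pyrrolidine (5 mol %), ethyl 3,4-dihydroxybenzoate (20 mol %), neat, 4 °C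
Reagents that add atoms: none
Why: In this enamine-mediated organocatalytic Michael addition the diphenylmethyl group shields one face of the E-enamine of propanal, so the enone adds to the open face and the future C28 stereocentre is set under catalyst control.

Step 15
Reactants: 25 (S)-2-methyl-5-oxohexanal
Product: 27 (S)-4-methylcyclohex-2-en-1-one, via aldol 26 (not isolated)
Conditions: LiOH (cat.), i-PrOH, rt
Reagents that add atoms: none
Why: Intramolecular aldol condensation of the methyl ketone onto the aldehyde closes the six-membered ring under mild hydroxide conditions, and the stereocentre, now the γ-carbon of the enone, should not be deprotonated.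

Step 16
Reactants: 27 (S)-4-methylcyclohex-2-en-1-one
Product: 28 trimethyl{[(3R,4S)-3,4-dimethylcyclohex-1-en-1-yl]oxy}silane
Conditions: Me2CuLi (1.3 equiv), Me3SiCl (2 equiv), THF, −78 °C; Et3N, then aq. NaHCO3
Reagents that add atoms: lithium dimethylcuprate, [Li+].C[Cu-]C; chlorotrimethylsilane, C[Si](C)(C)Cl
Why: Silyl chloride-accelerated cuprate conjugate addition delivers methyl anti to the C4 methyl group and traps the enolate regiospecifically as the silyl enol ether; the new C3 centre is erased in step 17.

Step 17
Reactants: 28 trimethyl{[(3R,4S)-3,4-dimethylcyclohex-1-en-1-yl]oxy}silane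
Product: 29 (S)-3,4-dimethylcyclohex-2-en-1-one
Conditions: Pd(OAc)2 (10 mol %), O2 (1 atm), DMSO, rt
Reagents that add atoms: none
Why: In this Saegusa–Ito oxidation the carbon-bound palladium enolate at C2 can only lose the C3 hydrogen, so the enone double bond returns regiospecifically and the C4 stereocentre is not involved.

Step 18
Reactants: 29 (S)-3,4-dimethylcyclohex-2-en-1-one
Product: 31 (S)-3,3,4-trimethylcyclohex-1-en-1-yl trifluoromethanesulfonate, via lithium enolate 30 (not isolated)
Conditions: Me2CuLi (1.5 equiv), Et2O, 0 °C; then PhNTf2, THF, 0 °C to rt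
Reagents that add atoms: lithium dimethylcuprate, [Li+].C[Cu-]C; N-phenylbis(trifluoromethanesulfonimide), FC(F)(F)S(=O)(=O)N(c1ccccc1)S(=O)(=O)C(F)(F)F
Why: Cuprate conjugate addition builds the gem-dimethyl carbon C30 and leaves the enolate on the side of that quaternary carbon, which O-triflation with PhNTf2 captures as a single regioisomer (McMurry–Scott enol triflate formation).

Step 19
Reactants: 31 (S)-3,3,4-trimethylcyclohex-1-en-1-yl trifluoromethanesulfonate
Product: 32 methyl (S)-3,3,4-trimethylcyclohex-1-ene-1-carboxylate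
Conditions: Pd(OAc)2 (5 mol %), PPh3 (10 mol %), CO (1 atm), MeOH, Et3N, DMF, 60 °C
Reagents that add atoms: carbon monoxide, [C-]#[O+]; methanol, CO
Why: Palladium-catalysed alkoxycarbonylation of an enol triflate (oxidative addition, CO insertion, methanolysis) installs the carbon that becomes the exocyclic methylene C25.

Step 20
Reactants: 32 methyl (S)-3,3,4-trimethylcyclohex-1-ene-1-carboxylate
Product: 33 [(S)-3,3,4-trimethylcyclohex-1-en-1-yl]methanol
Conditions: i-Bu2AlH (2.3 equiv), CH2Cl2, −78 to 0 °C
Reagents that add atoms: none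
Why: i-Bu2AlH reduces the conjugated ester in 1,2-fashion to the allylic alcohol.

Step 21
Reactants: 33 [(S)-3,3,4-trimethylcyclohex-1-en-1-yl]methanol
Product: 35 ethyl 2-[(1S,3S)-2,2,3-trimethyl-6-methylidenecyclohexyl]acetate, via ketene acetal 34 (not isolated)
Conditions: MeC(OEt)3 (10 equiv), EtCO2H (cat.), 140 °C, EtOH distilled off
Reagents that add atoms: triethyl orthoacetate, CC(OCC)(OCC)OCC
Why: In this Johnson–Claisen rearrangement the [3,3] shift forms the C22–C23 bond and the exocyclic methylene in one event, and C23 should be set by substrate control because axial bond formation on the half-chair that keeps the C28 methyl equatorial occurs anti to the pseudoaxial methyl on C30 and trans to the C28 methyl, as the target requires.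

Step 22
Reactants: 35 ethyl 2-[(1S,3S)-2,2,3-trimethyl-6-methylidenecyclohexyl]acetate
Product: 36 2-[(1S,3S)-2,2,3-trimethyl-6-methylidenecyclohexyl]ethan-1-ol
Conditions: LiAlH4, Et2O, 0 °C
Reagents that add atoms: none
Why: Hydride reduction of the ester gives the primary alcohol, and C23 is β to the carbonyl and cannot epimerise.

Step 23
Reactants: 36 2-[(1S,3S)-2,2,3-trimethyl-6-methylidenecyclohexyl]ethan-1-ol
Product: 37 (1S,3S)-1-(2-iodoethyl)-2,2,3-trimethyl-6-methylidenecyclohexane
Conditions: I2, PPh3, imidazole, CH2Cl2, 0 °C to rt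
Reagents that add atoms: iodine, II
Why: Appel-type iodination of the primary alcohol runs under near-neutral conditions that leave the exocyclic alkene in place.

Step 24
Reactants: 37 (1S,3S)-1-(2-iodoethyl)-2,2,3-trimethyl-6-methylidenecyclohexane
Product: 38 4-[(1S,3S)-2,2,3-trimethyl-6-methylidenecyclohexyl]but-1-yne
Conditions: LiC≡CH·H2NCH2CH2NH2 (2 equiv), DMSO, rt
Reagents that add atoms: lithium acetylide–ethylenediamine complex, [Li+].[C-]#C.NCCN
Why: SN2 alkylation of the acetylide by an unhindered primary iodide in a dipolar aprotic solvent gives the terminal alkyne directly.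

Step 25
Reactants: 38 4-[(1S,3S)-2,2,3-trimethyl-6-methylidenecyclohexyl]but-1-yne
Product: 41 (2E)-3-methyl-5-[(1S,3S)-2,2,3-trimethyl-6-methylidenecyclohexyl]pent-2-en-1-ol, via alkenylalane 39 (not isolated), via lithium alkenylaluminate 40 (not isolated)
Conditions: Me3Al (3 equiv), Cp2ZrCl2 (0.5 equiv), CH2Cl2, rt; volatiles removed; n-BuLi, hexane/THF, −78 to 0 °C; (CH2O)n, THF, rt
Reagents that add atoms: trimethylaluminium, C[Al](C)C; formaldehyde (from paraformaldehyde), C=O
Why: Negishi zirconium-catalysed methylalumination adds methyl and aluminium syn with methyl on the internal carbon, and the derived aluminate is hydroxymethylated with retention, so the E-allylic alcohol should form as a single geometric isomer while the exocyclic methylene stays inert.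

Step 26
Reactants: 41 (2E)-3-methyl-5-[(1S,3S)-2,2,3-trimethyl-6-methylidenecyclohexyl]pent-2-en-1-ol
Product: 42 diethyl (2E)-3-methyl-5-[(1S,3S)-2,2,3-trimethyl-6-methylidenecyclohexyl]pent-2-en-1-yl phosphate
Conditions: ClP(O)(OEt)2, Et3N, DMAP (cat.), CH2Cl2, 0 °C
Reagents that add atoms: diethyl chlorophosphate, CCOP(=O)(Cl)OCC
Why: O-phosphorylation of the primary allylic alcohol under amine base gives the phosphate without allylic transposition.

**Fragment union**

Step 27
Reactants: 22 (3S,6E,10R)-3,7,10,11-tetramethyldodeca-6,11-dien-1-yne; 42 diethyl (2E)-3-methyl-5-[(1S,3S)-2,2,3-trimethyl-6-methylidenecyclohexyl]pent-2-en-1-yl phosphate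
Product: 44 (3S,4E,6S,9E,13R)-3,6,10,13,14-pentamethyl-3-{2-[(1S,3S)-2,2,3-trimethyl-6-methylidenecyclohexyl]ethyl}pentadeca-1,4,9,14-tetraene (target), via alkenylalane 43 (not isolated)
Conditions: 22, i-Bu2AlH (1.0 equiv), hexanes, 55 °C; then 42, chiral sulfonate-bearing imidazolinium salt (NHC precursor, 5 mol %), CuCl2·2H2O (5 mol %), THF, −15 °C
Reagents that add atoms: none
Why: syn-Hydroalumination of the terminal alkyne gives the E-alkenylalane, whose alkenyl group the chiral NHC–copper complex transfers to the γ-carbon of the E-allylic phosphate in an enantioselective SN2′ allylic substitution; the C5=C6 geometry thus comes from the hydroalumination and quaternary C3 (S) is set by the catalyst, the existing stereocentres being too remote to interfere.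

**Compound list**

1 | (S)-(−)-limonene | CC1=CC[C@H](CC1)C(C)=C | starting material
2 | (4S)-limonene 1,2-oxide (cis/trans mixture) | CC12OC1C[C@H](CC2)C(C)=C | intermediate
3 | (4S)-1-methyl-4-(prop-1-en-2-yl)cyclohexane-1,2-diol (not isolated) | CC1(O)C(O)C[C@H](CC1)C(C)=C | intermediate
4 | (S)-6-oxo-3-(prop-1-en-2-yl)heptanal | CC(=O)CC[C@@H](CC=O)C(C)=C | intermediate
5 | (S)-6-oxo-3-(prop-1-en-2-yl)heptanoic acid | CC(=O)CC[C@@H](CC(=O)O)C(C)=C | intermediate
6 | 2-thioxopyridin-1(2H)-yl (S)-6-oxo-3-(prop-1-en-2-yl)heptanoate (Barton ester, not isolated) | CC(=O)CC[C@@H](CC(=O)ON1C=CC=CC1=S)C(C)=C | intermediate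
7 | (R)-5,6-dimethylhept-6-en-2-one | CC(=O)CC[C@@H](C)C(C)=C | intermediate
8 | diethyl (R)-5,6-dimethylhepta-1,6-dien-2-yl phosphate (not isolated) | C=C(OP(=O)(OCC)OCC)CC[C@@H](C)C(C)=C | intermediate
9 | (R)-5,6-dimethylhept-6-en-1-yne | C#CCC[C@@H](C)C(=C)C | intermediate
10 | (S)-methylsuccinic acid | OC(=O)[C@@H](C)CC(=O)O | starting material
11 | (S)-methylsuccinic anhydride | O=C1[C@@H](C)CC(=O)O1 | intermediate
12 | (S)-4-hydroxy-2-methylbutanoic acid (not isolated) | OC(=O)[C@@H](C)CCO | intermediate
13 | (S)-3-methyloxolan-2-one | O=C1[C@@H](C)CCO1 | intermediate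
14 | (3S)-3-methyloxolan-2-ol (anomeric mixture) | OC1[C@@H](C)CCO1 | intermediate
15 | (S)-3-methylpent-4-yn-1-ol | C#C[C@@H](C)CCO | intermediate
16 | trimethyl{[(3S)-3-methyl-5-(trimethylsilyl)pent-4-yn-1-yl]oxy}silane (not isolated) | C[Si](C)(C)C#C[C@@H](C)CCO[Si](C)(C)C | intermediate
17 | (S)-3-methyl-5-(trimethylsilyl)pent-4-yn-1-ol | C[Si](C)(C)C#C[C@@H](C)CCO | intermediate
18 | (S)-(5-iodo-3-methylpent-1-yn-1-yl)trimethylsilane | C[Si](C)(C)C#C[C@@H](C)CCI | intermediate
19 | dimethyl[(1E,5R)-2,5,6-trimethylhepta-1,6-dien-1-yl]alumane (not isolated) | C[Al](C)/C=C(\C)CC[C@@H](C)C(=C)C | intermediate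
20 | chloro[(1E,5R)-2,5,6-trimethylhepta-1,6-dien-1-yl]zinc (not isolated) | Cl[Zn]/C=C(\C)CC[C@@H](C)C(=C)C | intermediate
21 | trimethyl[(3S,6E,10R)-3,7,10,11-tetramethyldodeca-6,11-dien-1-yn-1-yl]silane | C[Si](C)(C)C#C[C@@H](C)CC/C=C(\C)CC[C@@H](C)C(=C)C | intermediate
22 | (3S,6E,10R)-3,7,10,11-tetramethyldodeca-6,11-dien-1-yne | C#C[C@@H](C)CC/C=C(\C)CC[C@@H](C)C(=C)C | intermediate
23 | propanal | CCC=O | starting material
24 | methyl vinyl ketone | CC(=O)C=C | starting material
25 | (S)-2-methyl-5-oxohexanal | O=C[C@@H](C)CCC(C)=O | intermediate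
26 | (4S)-3-hydroxy-4-methylcyclohexan-1-one (not isolated) | O=C1CC(O)[C@@H](C)CC1 | intermediate
27 | (S)-4-methylcyclohex-2-en-1-one | O=C1C=C[C@@H](C)CC1 | intermediate
28 | trimethyl{[(3R,4S)-3,4-dimethylcyclohex-1-en-1-yl]oxy}silane | C[Si](C)(C)OC1=C[C@H](C)[C@@H](C)CC1 | intermediate
29 | (S)-3,4-dimethylcyclohex-2-en-1-one | O=C1C=C(C)[C@@H](C)CC1 | intermediate
30 | lithium (S)-3,3,4-trimethylcyclohex-1-en-1-olate (not isolated) | [Li+].[O-]C1=CC(C)(C)[C@@H](C)CC1 | intermediate
31 | (S)-3,3,4-trimethylcyclohex-1-en-1-yl trifluoromethanesulfonate | FC(F)(F)S(=O)(=O)OC1=CC(C)(C)[C@@H](C)CC1 | intermediate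
32 | methyl (S)-3,3,4-trimethylcyclohex-1-ene-1-carboxylate | COC(=O)C1=CC(C)(C)[C@@H](C)CC1 | intermediate
33 | [(S)-3,3,4-trimethylcyclohex-1-en-1-yl]methanol | OCC1=CC(C)(C)[C@@H](C)CC1 | intermediate
34 | (S)-1-{[(1-ethoxyethenyl)oxy]methyl}-3,3,4-trimethylcyclohex-1-ene (not isolated) | C=C(OCC)OCC1=CC(C)(C)[C@@H](C)CC1 | intermediate
35 | ethyl 2-[(1S,3S)-2,2,3-trimethyl-6-methylidenecyclohexyl]acetate | CCOC(=O)C[C@H]1C(=C)CC[C@H](C)C1(C)C | intermediate
36 | 2-[(1S,3S)-2,2,3-trimethyl-6-methylidenecyclohexyl]ethan-1-ol | OCC[C@H]1C(=C)CC[C@H](C)C1(C)C | intermediate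
37 | (1S,3S)-1-(2-iodoethyl)-2,2,3-trimethyl-6-methylidenecyclohexane | ICC[C@H]1C(=C)CC[C@H](C)C1(C)C | intermediate
38 | 4-[(1S,3S)-2,2,3-trimethyl-6-methylidenecyclohexyl]but-1-yne | C#CCC[C@H]1C(=C)CC[C@H](C)C1(C)C | intermediate
39 | dimethyl{(1E)-2-methyl-4-[(1S,3S)-2,2,3-trimethyl-6-methylidenecyclohexyl]but-1-en-1-yl}alumane (not isolated) | C[Al](C)/C=C(\C)CC[C@H]1C(=C)CC[C@H](C)C1(C)C | intermediate
40 | lithium butyl(dimethyl){(1E)-2-methyl-4-[(1S,3S)-2,2,3-trimethyl-6-methylidenecyclohexyl]but-1-en-1-yl}aluminate (not isolated) | [Li+].CCCC[Al-](C)(C)/C=C(\C)CC[C@H]1C(=C)CC[C@H](C)C1(C)C | intermediate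
41 | (2E)-3-methyl-5-[(1S,3S)-2,2,3-trimethyl-6-methylidenecyclohexyl]pent-2-en-1-ol | OC/C=C(\C)CC[C@H]1C(=C)CC[C@H](C)C1(C)C | intermediate
42 | diethyl (2E)-3-methyl-5-[(1S,3S)-2,2,3-trimethyl-6-methylidenecyclohexyl]pent-2-en-1-yl phosphate | CCOP(=O)(OCC)OC/C=C(\C)CC[C@H]1C(=C)CC[C@H](C)C1(C)C | intermediate
43 | diisobutyl[(1E,3S,6E,10R)-3,7,10,11-tetramethyldodeca-1,6,11-trien-1-yl]alumane (not isolated) | CC(C)C[Al](CC(C)C)/C=C/[C@@H](C)CC/C=C(\C)CC[C@@H](C)C(=C)C | intermediate
44 | CNP0186101.1, (3S,4E,6S,9E,13R)-3,6,10,13,14-pentamethyl-3-{2-[(1S,3S)-2,2,3-trimethyl-6-methylidenecyclohexyl]ethyl}pentadeca-1,4,9,14-tetraene | C=C[C@@](C)(/C=C/[C@@H](C)CC/C=C(\C)CC[C@@H](C)C(=C)C)CC[C@H]1C(=C)CC[C@H](C)C1(C)C | target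

**Step count and risk**

Total step count: 27. Longest linear sequence: 14 steps (steps 14–26, then step 27).

Steps most likely to fail:

Step 12. The cross-coupling stage may go wrong in two ways: methyl groups left on aluminium or zinc may transfer in competition with the alkenyl group, and the alkylpalladium intermediate may lose a β-hydrogen, so that the iodide is consumed without forming C10–C11. The fallback reverses the roles of the two partners and sets out from 9 and 18. The alkenylalane 19 is quenched with I2 to give (R,E)-1-iodo-2,5,6-trimethylhepta-1,6-diene F1. Iodide 18 is converted by zinc insertion (Zn dust, LiCl, THF) into [(3S)-3-methyl-5-(trimethylsilyl)pent-4-yn-1-yl]zinc iodide F2. The two are joined by a Negishi coupling with Pd(dppf)Cl2 in THF, which comes back to the route at 21. Oxidative addition then occurs at the sp2 iodide and no methyl–metal species is present.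

Step 21. The rearrangement may show poor facial selectivity at C23, giving trans and cis ring diastereomers that cannot be corrected later because C23 is not epimerisable in the ester. The fallback forms the C22–C23 bond by enolate alkylation and sets out from 29. Cuprate addition as in step 18 gives enolate 30, which is alkylated with ethyl bromoacetate (DMPU, THF) to ethyl 2-[(1R,3S)-2,2,3-trimethyl-6-oxocyclohexyl]acetate F3. In F3 the C23 centre is α to the ketone, so the diastereomers can be separated and the unwanted one re-equilibrated with base. Non-basic Takai–Lombardo methylenation (Zn, CH2Br2, TiCl4) of the ketone then comes back to the route at 35.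

Step 27. The copper-catalysed substitution may give insufficient facial selectivity at C3 or some direct SN2 substitution, and C3 epimers would be hard to separate; part of the alkyne may also be lost by deprotonation during hydroalumination. The fallback sets C3 by reagent control and a stereospecific opening, and sets out from 41 and 22.
- Sharpless epoxidation of 41 (Ti(OiPr)4, D-(−)-diisopropyl tartrate, t-BuOOH, CH2Cl2, −20 °C) should give {(2R,3R)-3-methyl-3-{2-[(1S,3S)-2,2,3-trimethyl-6-methylidenecyclohexyl]ethyl}oxiran-2-yl}methanol F4, by analogy with geraniol.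
- Alkyne 22 is aluminated (Me3Al, cat. Et3N) to dimethyl[(3S,6E,10R)-3,7,10,11-tetramethyldodeca-6,11-dien-1-yn-1-yl]alumane F5.
- F5 opens F4 at the tertiary carbon with inversion to (2S,3R)-3-methyl-3-[(3S,6E,10R)-3,7,10,11-tetramethyldodeca-6,11-dien-1-yn-1-yl]-5-[(1S,3S)-2,2,3-trimethyl-6-methylidenecyclohexyl]pentane-1,2-diol F6.
- Na in liquid NH3 reduces the alkyne to the E-alkene, giving (2S,3R)-3-methyl-3-[(1E,3S,6E,10R)-3,7,10,11-tetramethyldodeca-1,6,11-trien-1-yl]-5-[(1S,3S)-2,2,3-trimethyl-6-methylidenecyclohexyl]pentane-1,2-diol F7.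
- Deoxygenation of the 1,2-diol to the vinyl group (I2, PPh3, imidazole, toluene, reflux) comes back to the route at the target 44.

**Further compounds**

F1 | step 12 | (R,E)-1-iodo-2,5,6-trimethylhepta-1,6-diene | I/C=C(\C)CC[C@@H](C)C(=C)C
F2 | step 12 | [(3S)-3-methyl-5-(trimethylsilyl)pent-4-yn-1-yl]zinc iodide | I[Zn]CC[C@H](C)C#C[Si](C)(C)C
F3 | step 21 | ethyl 2-[(1R,3S)-2,2,3-trimethyl-6-oxocyclohexyl]acetate | CCOC(=O)C[C@H]1C(=O)CC[C@H](C)C1(C)C
F4 | step 27 | {(2R,3R)-3-methyl-3-{2-[(1S,3S)-2,2,3-trimethyl-6-methylidenecyclohexyl]ethyl}oxiran-2-yl}methanol | OC[C@H]1O[C@]1(C)CC[C@H]2C(=C)CC[C@H](C)C2(C)C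
F5 | step 27 | dimethyl[(3S,6E,10R)-3,7,10,11-tetramethyldodeca-6,11-dien-1-yn-1-yl]alumane | C[Al](C)C#C[C@@H](C)CC/C=C(\C)CC[C@@H](C)C(=C)C
F6 | step 27 | (2S,3R)-3-methyl-3-[(3S,6E,10R)-3,7,10,11-tetramethyldodeca-6,11-dien-1-yn-1-yl]-5-[(1S,3S)-2,2,3-trimethyl-6-methylidenecyclohexyl]pentane-1,2-diol | OC[C@@H](O)[C@@](C)(C#C[C@@H](C)CC/C=C(\C)CC[C@@H](C)C(=C)C)CC[C@H]1C(=C)CC[C@H](C)C1(C)C
F7 | step 27 | (2S,3R)-3-methyl-3-[(1E,3S,6E,10R)-3,7,10,11-tetramethyldodeca-1,6,11-trien-1-yl]-5-[(1S,3S)-2,2,3-trimethyl-6-methylidenecyclohexyl]pentane-1,2-diol | OC[C@@H](O)[C@@](C)(/C=C/[C@@H](C)CC/C=C(\C)CC[C@@H](C)C(=C)C)CC[C@H]1C(=C)CC[C@H](C)C1(C)C
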